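Readings and results stem from a simulated flask with constants of no real substance, noise included.

I had no constants, so I answered your quick question from the three earlier runs.

in all of them: Wu 17 mM; Ky 17 mM; Wa 0.12 mol%
- amber: Lx 0.094 equiv; Uj 1.7 mM; run made earlier
- grey: Lx 1.1 equiv; Uj 1.7 mM; run made earlier
- red: Lx 9.4 equiv; Uj 1.7 mM; run made earlier
- north: Lx 0.120 equiv; Uj 1.70 mM; time 6.0 h
- north-west: Lx 0.300 equiv; Uj 1.70 mM; time 6.0 h
- south-west: Lx 1.00 equiv; Uj 1.70 mM; time 6.0 h
- south: Lx 3.00 equiv; Uj 1.70 mM; time 6.0 h
- south-east: Lx 10.0 equiv; Uj 1.70 mM; time 6.0 h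

| run | time / h | Eb / % | Yx / % |
|---|---|---|---|
| amber | 0.833 | 3 | 0 |
| amber | 1.50 | 4 | 3 |
| amber | 2.50 | 8 | 1 |
| amber | 3.00 | 3 | 0 |
| amber | 4.00 | 4 | 0 |
| grey | 0.833 | 10 | 2 |
| grey | 1.50 | 11 | 1 |
| grey | 2.50 | 20 | 3 |
| grey | 3.00 | 23 | 5 |
| grey | 4.00 | 27 | 8 |
| red | 0.333 | 11 | 12 |
| red | 0.667 | 26 | 20 |
| red | 1.33 | 41 | 34 |
| red | 2.00 | 48 | 45 |
| red | 4.00 | 52 | 47 |

(scatter of a reading: 2 percentage points)

- Wa is single-handed; Wu and Ky are mirror images of each other, charged as a racemate, each of them at the stated concentration
- what was read earlier has a scatter of 2 percentage points, one standard deviation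
- candidate steps: Lx + Xi -> Wa + Yx; Lx + Uj -> Ze; Lx + Uv -> Wa + Eb; Wa + Ky <-> Xi; Wa + Wu <-> Uv
- an excess is the difference of the two amounts in percent of their sum
- "hardly changes" means that all values lie within two and a half points (for a concentration: within two and a half percent of the largest)

- excess of Eb over Yx at the end for north, north-west, south-west, south, south-east, in this order
- how that number moves from the first to the last of them (falls, then rises / falls all the way / hardly changes / rises, then falls / rises all the way)

I assumed each enantiomer went at a rate proportional to its own amount, with one common factor for catalyst and Lx. Dividing the two rates and integrating then gives a fixed ratio. Grey's readings at 4.00 h, with their scatter, put the fraction of its Wu left at 0.460 and of its Ky at 0.840. So the selectivity factor s, the logarithm of the first fraction over the logarithm of the second, read 4.45. Red at 1.33 h read 1.50, lower than grey, so I took s to fall as Lx rose.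

On that assumption the excess early in a run is s less one over s plus one, which for grey's s is 63.3 %. I put north and north-west above that. For south-west I carried grey's pace on to 6.0 h, and so estimated 0.312 of the Wu and 0.770 of the Ky left, an excess of 49.9 %. Red's last reading, 52 % against 47 %, put south-east near zero.

Your forecast ran 72 %, 69 %, 55 %, 18 %, 0.5 %, and its shape was falls all the way. It held that “at low Lx, conversion is limited by Lx and the excess stays near 70%”. At south-west it stood above my figure.

The flasks gave 82.1 %, 78.6 %, 63.3 %, 15.1 %, 0 %, and the shape was falls all the way.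

    Lx + Xi → Wa + Yx (k = 130 /M/min)
    Lx + Uj → Ze (k = 0.380 /M/min)
    Lx + Uv → Wa + Eb (k = 280 /M/min)
    Wa + Ky ⇌ Xi (K = 180 /M, k = 3100 /M/min)
    Wa + Wu ⇌ Uv (K = 990 /M, k = 2500 /M/min)

I put the fractions left at the end into the same ratio. South-west gave 6.33, against grey's reading of 4.45. North gave 10.5, higher than south-west, and s less one over s plus one turned that into 82.6 %. North's s stood so high because Xi returned to Wa + Ky. With that return taken away, north's excess went from 82.1 % to −80.8 %.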